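The 1,2-dioxane (numbered O1, O2, C3 with the acetic acid arm, C4, C5, C6) is cut at C5–C6 and O2–C3. This separates a C6–O1–O2 unit that carries the whole side chain from a C3–C4–C5 unit that carries the C4 ethyl group. The key step, a formal [3+3] annulation, exploits the quaternary peroxide carbon C6 as a latent peroxycarbenium ion and the 1,3-relationship of C5 to the oxygenated C3 as a homoenolate: the silyl peroxyketal of an open-chain ketone ionises and is attacked by the CH2 carbon of an enantiopure trans-2-ethylcyclopropyl silyl ether, whose ring opens and recloses through the peroxide oxygen. The acetic acid arm and the enone are added afterwards.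

Key step: step 12

Remark: in steps 2 and 5 the ligand enantiomer named is the one expected to give the configuration shown; if the sense of induction is the opposite one, the mirror-image ligand serves.
Remark: step 12 creates C6 with little inherent bias; the route is drawn for the (6R) series, and the (6S) epimer is removed by chromatography at 21 or at 23.

Step 1
Reactants: 1 (E)-pent-2-en-1-ol
Product: 2 methyl (E)-pent-2-en-1-yl carbonate
Conditions: ClCO2Me, pyridine, CH2Cl2, 0 °C
Reagents that add atoms: methyl chloroformate, COC(=O)Cl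
Why: Acylation of the primary allylic alcohol by the chloroformate (nucleophilic acyl substitution) installs the carbonate leaving group for allylic substitution; no stereocentre is formed.

Step 2
Reactants: 2 methyl (E)-pent-2-en-1-yl carbonate; 3 dimethyl malonate
Product: 4 dimethyl 2-[(3R)-pent-1-en-3-yl]propanedioate
Conditions: [Ir(cod)Cl]2 (2 mol %), (Sa,S,S)-O,O'-(1,1'-binaphthalene-2,2'-diyl) N,N-bis(1-phenylethyl)phosphoramidite (4 mol %), 1,5,7-triazabicyclo[4.4.0]dec-5-ene (8 mol %), THF, rt
Reagents that add atoms: none
Why: Iridium-catalysed asymmetric allylic alkylation: the cyclometalated iridium phosphoramidite complex ionises the carbonate, whose methoxide deprotonates the malonate, and directs attack to the substituted allyl terminus, so that the branched product should form with C3 set by the ligand (catalyst control).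

Step 3
Reactants: 4 dimethyl 2-[(3R)-pent-1-en-3-yl]propanedioate
Product: 5 methyl (3S)-3-ethylpent-4-enoate
Conditions: NaCl, H2O, DMSO, 150 °C
Reagents that add atoms: none
Why: Krapcho dealkoxycarbonylation (chloride SN2 attack at an ester methyl group, decarboxylation, protonation) removes one ester, and the stereocentre, which is not alpha to a carbonyl group, is untouched.

Step 4
Reactants: 5 methyl (3S)-3-ethylpent-4-enoate; 6 diethyl (2-oxobutyl)phosphonate
Product: 8 (4E,7S)-7-ethylnona-4,8-dien-3-one, via (3S)-3-ethylpent-4-enal 7 (not isolated)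
Conditions: i-Bu2AlH, CH2Cl2, −78 °C, then MeOH and aq. potassium sodium tartrate; crude 7, then 6, LiCl, i-Pr2NEt, MeCN, rt
Reagents that add atoms: none
Why: Reduction of the ester at low temperature stops at the aldehyde through the tetrahedral aluminium hemiacetal, and the Horner–Wadsworth–Emmons reaction with LiCl and an amine base should give the E-enone without touching the stereocentre, which is beta to the aldehyde and cannot epimerise.

Step 5
Reactants: 8 (4E,7S)-7-ethylnona-4,8-dien-3-one
Product: 9 (5S,7S)-7-ethyl-5-methylnon-8-en-3-one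
Conditions: MeMgBr, CuBr·SMe2 (5 mol %), (S)-1-[(Rp)-2-(diphenylphosphino)ferrocenyl]ethyldicyclohexylphosphine (6 mol %), t-BuOMe, −78 °C
Reagents that add atoms: methylmagnesium bromide, C[Mg]Br
Why: Copper-catalysed asymmetric conjugate addition of a Grignard reagent to an acyclic enone; the new C5 stereocentre is set by the ferrocenyl diphosphine (reagent control), because the existing C7 centre is remote, and the terminal alkene does not react.

Step 6
Reactants: 9 (5S,7S)-7-ethyl-5-methylnon-8-en-3-one
Product: 10 (3RS,5S,7S)-7-ethyl-3-methoxy-5-methylnon-8-en-3-yl hydroperoxide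
Conditions: urea–hydrogen peroxide, Sc(OTf)3 (10 mol %), MeOH, rt
Reagents that add atoms: hydrogen peroxide, OO; methanol, CO
Why: Lewis acid-catalysed addition of H2O2 and methanol to the ketone (hydroperoxy ketal formation) should give the alpha-methoxy hydroperoxide and leave the alkene untouched; the new ketal centre forms as both epimers and becomes planar again in step 12.

Step 7
Reactants: 10 (3RS,5S,7S)-7-ethyl-3-methoxy-5-methylnon-8-en-3-yl hydroperoxide
Product: 11 triethyl{[(3RS,5S,7S)-7-ethyl-3-methoxy-5-methylnon-8-en-3-yl]peroxy}silane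
Conditions: Et3SiCl, imidazole, DMF, 0 °C
Reagents that add atoms: chlorotriethylsilane, CC[Si](Cl)(CC)CC
Why: O-Silylation of the hydroperoxide (nucleophilic substitution at silicon) gives the triethylsilyl peroxyketal, a storable precursor of the peroxycarbenium ion, and creates no stereocentre.

Step 8
Reactants: 12 (2R)-2-ethyloxirane; 13 diethyl (cyanomethyl)phosphonate
Product: 14 (1S,2S)-2-ethylcyclopropane-1-carbonitrile
Conditions: NaH, 1,2-dimethoxyethane, rt; then 12, sealed tube, 110 °C
Reagents that add atoms: none
Why: Wadsworth–Emmons cyclopropanation: the phosphonate carbanion opens the epoxide at CH2, the phosphoryl group moves to the alkoxide, and the nitrile-stabilised carbanion displaces the phosphate with inversion at the former epoxide carbon, so that C2 is fixed by the epoxide and the nitrile takes the trans (thermodynamic) position.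

Step 9
Reactants: 14 (1S,2S)-2-ethylcyclopropane-1-carbonitrile
Product: 16 1-[(1S,2S)-2-ethylcyclopropyl]ethan-1-one, via magnesium ketimide 15 (not isolated)
Conditions: MeMgBr, Et2O, 0 °C to reflux; then aq. HCl, 0 °C
Reagents that add atoms: methylmagnesium bromide, C[Mg]Br; water, O
Why: Addition of the Grignard reagent to the nitrile stops at the magnesium ketimide, which is hydrolysed to the methyl ketone; both cyclopropane stereocentres are kept in the trans arrangement.

Step 10
Reactants: 16 1-[(1S,2S)-2-ethylcyclopropyl]ethan-1-one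
Product: 17 (1S,2S)-2-ethylcyclopropyl acetate
Conditions: (CF3CO)2O, urea–hydrogen peroxide, Na2HPO4, CH2Cl2, 0 °C to rt
Reagents that add atoms: trifluoroperacetic acid (formed in the flask), OOC(=O)C(F)(F)F
Why: Baeyer–Villiger oxidation, in which the secondary cyclopropyl group migrates in preference to methyl and with retention of configuration, converts the acetyl group into the acetate of the cyclopropanol.

Step 11
Reactants: 17 (1S,2S)-2-ethylcyclopropyl acetate
Product: 19 triethyl{[(1S,2S)-2-ethylcyclopropyl]oxy}silane, via lithium (1S,2S)-2-ethylcyclopropan-1-olate 18 (not isolated)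
Conditions: MeLi (2.1 equiv), Et2O, −78 °C; then Et3SiCl, −78 to 0 °C
Reagents that add atoms: chlorotriethylsilane, CC[Si](Cl)(CC)CC
Why: Double addition of MeLi to the ester carbonyl releases the lithium cyclopropanolate under aprotic conditions that do not open the ring, and O-silylation with retention gives the siloxycyclopropane.

Step 12
Reactants: 11 triethyl{[(3RS,5S,7S)-7-ethyl-3-methoxy-5-methylnon-8-en-3-yl]peroxy}silane; 19 triethyl{[(1S,2S)-2-ethylcyclopropyl]oxy}silane
Product: 21 (3RS,4S,6R)-4,6-diethyl-6-[(2S,4S)-4-ethyl-2-methylhex-5-en-1-yl]-3-methoxy-1,2-dioxane, via 3-triethylsilyloxy-1,2-dioxane 20 (not isolated)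
Conditions: 19 (2 equiv), Me3SiOTf (0.3 equiv), 2,6-di-tert-butyl-4-methylpyridine (0.1 equiv), CH2Cl2, −78 °C; then MeOH, −78 to −20 °C
Reagents that add atoms: methanol, CO
Why: Proposed new method: Me3SiOTf ionises the C–OMe bond of 11 to a triethylsilylperoxy carbenium ion at C6, which is attacked by the unsubstituted CH2 carbon (C5) of the donor-activated cyclopropane 19 with cleavage of the bond between that carbon and the oxygen-bearing carbon, so that the latter (C3) becomes a silyloxocarbenium ion; the silylated peroxide oxygen O2 then closes the 1,2-dioxane on C3 in a 6-exo-trig attack on the exocyclic C=O+ and releases the silyl cation to give 20, which methanolysis converts into the stable methyl peroxyacetal 21. The closest known reactions are the Lewis acid-mediated [3+2] annulation of silyl peroxycarbenium ions with alkenes to 1,2-dioxolanes, the additions of allylsilanes and silyl enol ethers to peroxycarbenium ions, and the electrophilic ring opening of siloxycyclopropanes as homoenolate equivalents, combined here into a formal [3+3] annulation. C4 is carried over unchanged from C2 of 19 because no bond to it is broken, and C3 forms as an anomeric mixture that is erased in step 13. C6 is created in the intermolecular C–C bond formation under the influence of the neighbouring C4 centre only, and since the ethyl group and the beta-branched C7 chain differ little in size the facial selectivity is expected to be modest, so that the (6S) epimer has to be separated. The step needs regioselective attack at the cyclopropane CH2 (secured by the oxygen donor and the lower substitution of that carbon), chemoselectivity over the terminal vinyl group (secured by the higher nucleophilicity and the excess of 19) and suppression of proton-induced ring opening (secured by the hindered pyridine base).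

Step 13
Reactants: 21 (3RS,4S,6R)-4,6-diethyl-6-[(2S,4S)-4-ethyl-2-methylhex-5-en-1-yl]-3-methoxy-1,2-dioxane
Product: 23 2-[(3S,4S,6R)-4,6-diethyl-6-[(2S,4S)-4-ethyl-2-methylhex-5-en-1-yl]-1,2-dioxan-3-yl]acetic acid, via trimethylsilyl ester 22 (not isolated)
Conditions: CH2=C(OSiMe3)2 (3 equiv), Me3SiOTf (0.3 equiv), CH2Cl2, −78 °C; then aq. citric acid
Reagents that add atoms: ketene bis(trimethylsilyl) acetal, C=C(O[Si](C)(C)C)O[Si](C)(C)C
Why: Lewis acid ionisation of the peroxyacetal gives the cyclic 1,2-dioxan-3-ylium (peroxycarbenium) ion, which adds the silyl ketene acetal in a Mukaiyama-type substitution known for 3-alkoxy-1,2-dioxanes and 1,2-dioxolanes; attack should be axial on the half-chair that keeps the C4 ethyl group and the C6 side chain pseudo-equatorial (the other half-chair suffers a 1,3-diaxial clash) and anti to the axial C6 ethyl group, which sets C3 cis to the C4 ethyl group, and the silyl ester is hydrolysed on work-up.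

Step 14
Reactants: 23 2-[(3S,4S,6R)-4,6-diethyl-6-[(2S,4S)-4-ethyl-2-methylhex-5-en-1-yl]-1,2-dioxan-3-yl]acetic acid; 24 but-3-en-2-one
Product: 25 2-[(3S,4S,6R)-4,6-diethyl-6-[(2S,4S,5E)-4-ethyl-2-methyl-7-oxooct-5-en-1-yl]-1,2-dioxan-3-yl]acetic acid (CNP0329238.3)
Conditions: 24 (5 equiv), second-generation Hoveyda–Grubbs catalyst, RuCl2(H2IMes)(=CH–C6H4-2-O-i-Pr) (5 mol %), CH2Cl2, 40 °C
Reagents that add atoms: none
Why: Olefin cross-metathesis of the terminal alkene with the electron-poor enone partner used in excess should give the E-enone under thermodynamic control with loss of ethene; ruthenium carbene catalysts tolerate dialkyl peroxides and carboxylic acids, and no stereocentre is touched.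

Compound list
1 | (E)-pent-2-en-1-ol | CC/C=C/CO | starting material
2 | methyl (E)-pent-2-en-1-yl carbonate | CC/C=C/COC(=O)OC | intermediate
3 | dimethyl malonate | COC(=O)CC(=O)OC | starting material
4 | dimethyl 2-[(3R)-pent-1-en-3-yl]propanedioate | CC[C@H](C=C)C(C(=O)OC)C(=O)OC | intermediate
5 | methyl (3S)-3-ethylpent-4-enoate | CC[C@H](C=C)CC(=O)OC | intermediate
6 | diethyl (2-oxobutyl)phosphonate | CCC(=O)CP(=O)(OCC)OCC | starting material
7 | (3S)-3-ethylpent-4-enal | CC[C@H](C=C)CC=O | intermediate (not isolated)
8 | (4E,7S)-7-ethylnona-4,8-dien-3-one | CC[C@H](C=C)C/C=C/C(=O)CC | intermediate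
9 | (5S,7S)-7-ethyl-5-methylnon-8-en-3-one | CC[C@H](C=C)C[C@H](C)CC(=O)CC | intermediate
10 | (3RS,5S,7S)-7-ethyl-3-methoxy-5-methylnon-8-en-3-yl hydroperoxide | CC[C@H](C=C)C[C@H](C)CC(OC)(OO)CC | intermediate
11 | triethyl{[(3RS,5S,7S)-7-ethyl-3-methoxy-5-methylnon-8-en-3-yl]peroxy}silane | CC[C@H](C=C)C[C@H](C)CC(OC)(OO[Si](CC)(CC)CC)CC | intermediate
12 | (2R)-2-ethyloxirane ((R)-1,2-epoxybutane) | CC[C@@H]1CO1 | starting material
13 | diethyl (cyanomethyl)phosphonate | CCOP(=O)(CC#N)OCC | starting material
14 | (1S,2S)-2-ethylcyclopropane-1-carbonitrile | CC[C@H]1C[C@@H]1C#N | intermediate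
15 | bromo({1-[(1S,2S)-2-ethylcyclopropyl]ethylidene}amino)magnesium | CC[C@H]1C[C@@H]1C(C)=N[Mg]Br | intermediate (not isolated)
16 | 1-[(1S,2S)-2-ethylcyclopropyl]ethan-1-one | CC[C@H]1C[C@@H]1C(C)=O | intermediate
17 | (1S,2S)-2-ethylcyclopropyl acetate | CC[C@H]1C[C@@H]1OC(C)=O | intermediate
18 | lithium (1S,2S)-2-ethylcyclopropan-1-olate | [Li+].CC[C@H]1C[C@@H]1[O-] | intermediate (not isolated)
19 | triethyl{[(1S,2S)-2-ethylcyclopropyl]oxy}silane | CC[C@H]1C[C@@H]1O[Si](CC)(CC)CC | intermediate
20 | triethyl({(3RS,4S,6R)-4,6-diethyl-6-[(2S,4S)-4-ethyl-2-methylhex-5-en-1-yl]-1,2-dioxan-3-yl}oxy)silane | CC[C@H](C=C)C[C@H](C)C[C@]1(CC)C[C@H](CC)C(O[Si](CC)(CC)CC)OO1 | intermediate (not isolated)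
21 | (3RS,4S,6R)-4,6-diethyl-6-[(2S,4S)-4-ethyl-2-methylhex-5-en-1-yl]-3-methoxy-1,2-dioxane | CC[C@H](C=C)C[C@H](C)C[C@]1(CC)C[C@H](CC)C(OC)OO1 | intermediate
22 | trimethylsilyl 2-[(3S,4S,6R)-4,6-diethyl-6-[(2S,4S)-4-ethyl-2-methylhex-5-en-1-yl]-1,2-dioxan-3-yl]acetate | CC[C@H](C=C)C[C@H](C)C[C@]1(CC)C[C@H](CC)[C@H](CC(=O)O[Si](C)(C)C)OO1 | intermediate (not isolated)
23 | 2-[(3S,4S,6R)-4,6-diethyl-6-[(2S,4S)-4-ethyl-2-methylhex-5-en-1-yl]-1,2-dioxan-3-yl]acetic acid | CC[C@H](C=C)C[C@H](C)C[C@]1(CC)C[C@H](CC)[C@H](CC(=O)O)OO1 | intermediate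
24 | but-3-en-2-one | CC(=O)C=C | starting material
25 | 2-[(3S,4S,6R)-4,6-diethyl-6-[(2S,4S,5E)-4-ethyl-2-methyl-7-oxooct-5-en-1-yl]-1,2-dioxan-3-yl]acetic acid | CC[C@H](/C=C/C(C)=O)C[C@H](C)C[C@]1(CC)C[C@H](CC)[C@H](CC(=O)O)OO1 | target

Total step count: 14 steps.
Longest linear sequence: 10 steps (steps 1 to 7, then 12 to 14); steps 8 to 11 build the cyclopropane partner in parallel.

Steps most likely to fail

Step 12 (proposed new method). The cyclopropane σ-bond may be too weak a nucleophile for the peroxycarbenium ion, so that proton loss from the cation, attack by the terminal alkene or acid-induced opening of 19 take over; in addition the facial selectivity at C6 may be low. The fallback uses known chemistry, sets out from 9 and 19 and comes back at 21. Compound 19 is opened with N-bromosuccinimide in methanol to (2R)-3-bromo-2-ethyl-1,1-dimethoxypropane F1. Its Grignard reagent (Mg, THF) is added to ketone 9 in the presence of CeCl3 to give the tertiary alcohol (2S,4RS,6S,8S)-2,4,8-triethyl-1,1-dimethoxy-6-methyldec-9-en-4-ol F2. Anhydrous H2O2 in Et2O with catalytic camphorsulfonic acid should then exchange one acetal methoxy group for a hydroperoxy group and close the ring by SN1 substitution at the tertiary carbinol, which gives 21 as its C6 epimers for separation.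

Step 13. Ionisation of the peroxyacetal may be followed by fragmentation of the O–O bond, or the nucleophile may add to the wrong face and give the 3,4-trans acid. The fallback sets out from 21 and comes back at 23. Aqueous acetic acid in THF hydrolyses 21 to the lactol (3RS,4S,6R)-4,6-diethyl-6-[(2S,4S)-4-ethyl-2-methylhex-5-en-1-yl]-1,2-dioxan-3-ol F3. A Horner–Wadsworth–Emmons reaction of its open hydroperoxy aldehyde form with trimethyl phosphonoacetate (LiCl, DBU), followed in the same flask by base-mediated intramolecular oxa-Michael addition of the hydroperoxide, should give methyl 2-[(3S,4S,6R)-4,6-diethyl-6-[(2S,4S)-4-ethyl-2-methylhex-5-en-1-yl]-1,2-dioxan-3-yl]acetate F4 together with its C3 epimer, which is separated. Me3SnOH in 1,2-dichloroethane cleaves the ester to 23.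

Step 14. Cross-metathesis of the alpha-branched terminal alkene may be slow, so that self-metathesis of the enone partner and decay of the catalyst in the presence of the peroxide and the acid compete. The fallback sets out from 23 and comes back at 25. OsO4 (catalytic) and NaIO4 with 2,6-lutidine in aqueous dioxane cleave the vinyl group to 2-[(3S,4S,6R)-4,6-diethyl-6-[(2S,4S)-4-formyl-2-methylhexyl]-1,2-dioxan-3-yl]acetic acid F5, and a Wittig reaction with 1-(triphenylphosphoranylidene)propan-2-one in CH2Cl2 gives 25 as the E-enone.

Further compounds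
F1 | step 12 | (2R)-3-bromo-2-ethyl-1,1-dimethoxypropane | CC[C@H](C(OC)OC)CBr
F2 | step 12 | (2S,4RS,6S,8S)-2,4,8-triethyl-1,1-dimethoxy-6-methyldec-9-en-4-ol | CC[C@H](C=C)C[C@H](C)CC(O)(CC)C[C@H](CC)C(OC)OC
F3 | step 13 | (3RS,4S,6R)-4,6-diethyl-6-[(2S,4S)-4-ethyl-2-methylhex-5-en-1-yl]-1,2-dioxan-3-ol | CC[C@H](C=C)C[C@H](C)C[C@]1(CC)C[C@H](CC)C(O)OO1
F4 | step 13 | methyl 2-[(3S,4S,6R)-4,6-diethyl-6-[(2S,4S)-4-ethyl-2-methylhex-5-en-1-yl]-1,2-dioxan-3-yl]acetate | CC[C@H](C=C)C[C@H](C)C[C@]1(CC)C[C@H](CC)[C@H](CC(=O)OC)OO1
F5 | step 14 | 2-[(3S,4S,6R)-4,6-diethyl-6-[(2S,4S)-4-formyl-2-methylhexyl]-1,2-dioxan-3-yl]acetic acid | CC[C@H](C=O)C[C@H](C)C[C@]1(CC)C[C@H](CC)[C@H](CC(=O)O)OO1
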